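**Strategy.** The N1-methyl-2-aminoimidazole ring of naamine G maps atom for atom onto creatinine: C5 is its acidic CH2, C4 its lactam carbonyl. Condensation with syringaldehyde at C5, hydrogenation and dehydrative chlorination therefore give, in three steps, a 2-acetamido-4-chloro-1-methyl-5-benzylimidazole, the precursor of the key step. A Negishi coupling with 4-methoxybenzylzinc chloride then joins the anisyl CH2 to imidazole C4 and completes the whole carbon skeleton in one operation, with no C4/C5 or N1/N3 regiochemical issue. The step exploits ring atom C4, flanked by N3 and C5, as the only sp2 carbon–halogen site, and a benzylic CH2 without β-hydrogens. Acid hydrolysis of two acetyl groups ends the route.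

Key step: step 4

Remark: naamine G has no stereocentre and no stereogenic double bond, so no configuration has to be set; the alkene geometry of 5 is erased in step 2, the racemic C5 stereocentre of 6 is erased in step 3, and 8 is taken as the commercial 0.5 M solution in THF.

Step 1
Reactants: 1 creatinine (2-amino-1-methyl-1,5-dihydro-4H-imidazol-4-one); 2 syringaldehyde (4-hydroxy-3,5-dimethoxybenzaldehyde)
Product: 5 (E)-N-[5-(4-acetoxy-3,5-dimethoxybenzylidene)-1-methyl-4-oxo-4,5-dihydro-1H-imidazol-2-yl]acetamide, via N2-acetylcreatinine 3 (not isolated), via syringaldehyde acetate 4 (not isolated)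
Conditions: Ac2O, NaOAc, 120 °C
Reagents that add atoms: acetic anhydride, CC(=O)OC(C)=O
Why: In this Erlenmeyer-type (Perkin/Knoevenagel) condensation the hot anhydride should first acetylate the phenol and the exocyclic nitrogen, which sharpens the aldehyde and acidifies the C5 methylene, and then take up the water of the aldol condensation, the E alkene (aryl turned away from N1-methyl) being expected but of no consequence.

Step 2
Reactants: 5 the arylidene diacetate
Product: 6 (±)-N-[5-(4-acetoxy-3,5-dimethoxybenzyl)-1-methyl-4-oxo-4,5-dihydro-1H-imidazol-2-yl]acetamide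
Conditions: H2 (3 bar), 10% Pd/C, AcOH–EtOAc, rt
Reagents that add atoms: none
Why: Heterogeneous catalytic hydrogenation should saturate the conjugated dehydroamino-acid-type C=C while aryl acetate, acetamide and the acylguanidine C=N stay intact, and the new C5 stereocentre is racemic and disappears on aromatisation in step 3.

Step 3
Reactants: 6 the 5-benzyl imidazol-4-one
Product: 7 4-[(2-acetamido-4-chloro-1-methyl-1H-imidazol-5-yl)methyl]-2,6-dimethoxyphenyl acetate
Conditions: POCl3, PhNMe2, MeCN, 80 °C
Reagents that add atoms: phosphoryl chloride, O=P(Cl)(Cl)Cl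
Why: Dehydrative chlorination of a tautomerisable lactam is the reaction type that turns N-acetylguanine derivatives into 6-chloropurines and 2-alkylimidazolin-4-ones into 4-chloroimidazoles, it should be driven here by the gain of imidazole aromaticity, and it is known to spare acetate esters and the N-acetyl group.

Step 4
Reactants: 7 the 4-chloroimidazole; 8 4-methoxybenzylzinc chloride
Product: 9 4-{[2-acetamido-4-(4-methoxybenzyl)-1-methyl-1H-imidazol-5-yl]methyl}-2,6-dimethoxyphenyl acetate
Conditions: XPhos Pd G3 (3 mol %), LiCl, THF, 60 °C, slow addition of 8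
Reagents that add atoms: none
Why: Negishi C(sp2)–C(sp3) cross-coupling: the electron-rich, bulky XPhos–Pd(0) species inserts into the C4–Cl bond of 7, the benzylic zinc reagent transmetallates, and reductive elimination forms the bond between the anisyl CH2 and imidazole C4. The closest known reaction type is the dialkylbiarylphosphine–palladium coupling of benzylic zinc chlorides with electron-rich five-membered heteroaryl chlorides, which also tolerates amide N–H groups when the zinc reagent is added slowly. No ring is closed and no stereocentre is created. Site selectivity is built into the substrate, because C4–Cl is the only carbon–halogen bond and stands on the former lactam carbon of creatinine, so the anisyl group can only end up next to N3 and the syringyl group next to N1-methyl. Chemoselectivity rests on the low basicity and low carbonyl affinity of the organozinc, which should leave aryl acetate and acetamide untouched, and on the inertness of this palladium catalyst towards aryl C–O bonds. The benzyl group has no β-hydrogen, so β-hydride elimination is excluded, and slow addition should keep homocoupling of the zinc reagent low.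

Step 5
Reactants: 9 the coupled diacetate
Product: 10 naamine G (4-{[2-amino-4-(4-methoxybenzyl)-1-methyl-1H-imidazol-5-yl]methyl}-2,6-dimethoxyphenol)
Conditions: 3 M aq HCl, 1,4-dioxane, 90 °C, N2; then NaHCO3
Reagents that add atoms: none
Why: Acid-catalysed hydrolysis, the standard release of 2-aminoimidazoles from their N-acetyl derivatives, should cleave the acylguanidine-type acetamide and the aryl acetate together while the product is shielded from oxidation as its imidazolium salt and the methyl ethers and benzylic C–C bonds are inert.

**Compound list**
1 | creatinine | CN1CC(=O)N=C1N | starting material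
2 | syringaldehyde | COc1cc(C=O)cc(OC)c1O | starting material
3 | N2-acetylcreatinine | CC(=O)NC1=NC(=O)CN1C | intermediate
4 | syringaldehyde acetate (4-formyl-2,6-dimethoxyphenyl acetate) | COc1cc(C=O)cc(OC)c1OC(C)=O | intermediate
5 | (E)-N-[5-(4-acetoxy-3,5-dimethoxybenzylidene)-1-methyl-4-oxo-4,5-dihydro-1H-imidazol-2-yl]acetamide | CC(=O)NC1=NC(=O)/C(=C\c2cc(OC)c(OC(C)=O)c(OC)c2)N1C | intermediate
6 | (±)-N-[5-(4-acetoxy-3,5-dimethoxybenzyl)-1-methyl-4-oxo-4,5-dihydro-1H-imidazol-2-yl]acetamide | CC(=O)NC1=NC(=O)C(Cc2cc(OC)c(OC(C)=O)c(OC)c2)N1C | intermediate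
7 | 4-[(2-acetamido-4-chloro-1-methyl-1H-imidazol-5-yl)methyl]-2,6-dimethoxyphenyl acetate | CC(=O)Nc1nc(Cl)c(Cc2cc(OC)c(OC(C)=O)c(OC)c2)n1C | intermediate
8 | 4-methoxybenzylzinc chloride | COc1ccc(C[Zn]Cl)cc1 | starting material
9 | 4-{[2-acetamido-4-(4-methoxybenzyl)-1-methyl-1H-imidazol-5-yl]methyl}-2,6-dimethoxyphenyl acetate | CC(=O)Nc1nc(Cc2ccc(OC)cc2)c(Cc2cc(OC)c(OC(C)=O)c(OC)c2)n1C | intermediate
10 | naamine G | COc1ccc(Cc2nc(N)n(C)c2Cc2cc(OC)c(O)c(OC)c2)cc1 | target

Total step count: 5. Longest linear sequence: 5 steps (1 to 10).

**Steps most likely to fail**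

Step 4. Oxidative addition into the electron-rich, ortho-substituted C4–Cl bond may be slow. The N3/acetamide pair may sequester palladium, and the zinc reagent may be used up meanwhile by protonation and homocoupling.

The fallback inverts the polarity, sets out from 7 and comes back at 10.
- Hydrogenolysis of the C–Cl bond (H2, Pd/C, NaOAc, AcOH) should give 4-[(2-acetamido-1-methyl-1H-imidazol-5-yl)methyl]-2,6-dimethoxyphenyl acetate F1.
- Hydrolysis (aq HCl, dioxane) should then give 4-[(2-amino-1-methyl-1H-imidazol-5-yl)methyl]-2,6-dimethoxyphenol F2.
- The free C4 of F2 is the enamine-type carbon of a 2-aminoimidazole, and in TFA the exocyclic nitrogen is masked as part of the protonated guanidine.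
- With p-anisaldehyde and Et3SiH in TFA, hydroxyalkylation at C4 should give racemic 4-({2-amino-4-[hydroxy(4-methoxyphenyl)methyl]-1-methyl-1H-imidazol-5-yl}methyl)-2,6-dimethoxyphenol F3.
- F3 ionises to a doubly stabilised cation and should be reduced in the same flask to 10.

Step 3. Phosphoryl chloride may activate the acetamide oxygen instead of the lactam, the acetyl groups may be lost to HCl, and the material may decompose at 80 °C before the lactam is converted.

The fallback replaces acidic dehydrative halogenation by mild trapping of the aromatic enolate. It sets out from 6 and comes back at 9. Et3N and PhNTf2 in MeCN at rt should sulfonylate the oxygen of the 4-hydroxyimidazole tautomer. The product should be 2-acetamido-5-(4-acetoxy-3,5-dimethoxybenzyl)-1-methyl-1H-imidazol-4-yl trifluoromethanesulfonate F4. This more reactive electrophile takes the place of 7 in the coupling with 8.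

Step 1. Over-acetylation, tar formation in the hot anhydride and incomplete condensation of the hindered aldehyde may give an inseparable mixture of acetylation states.

The fallback separates carbon–carbon bond formation from protection. It sets out from 1 and 2 and comes back at 5. A solvent-free melt of the unprotected partners at 160–170 °C, a thermal Knoevenagel condensation of free creatinine, should give (E)-2-amino-5-(4-hydroxy-3,5-dimethoxybenzylidene)-1-methyl-1,5-dihydro-4H-imidazol-4-one F5. This is then acetylated on O and N under mild conditions (Ac2O, pyridine, DMAP, rt).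

**Further compounds**
F1 | step 4 | 4-[(2-acetamido-1-methyl-1H-imidazol-5-yl)methyl]-2,6-dimethoxyphenyl acetate | CC(=O)Nc1ncc(Cc2cc(OC)c(OC(C)=O)c(OC)c2)n1C
F2 | step 4 | 4-[(2-amino-1-methyl-1H-imidazol-5-yl)methyl]-2,6-dimethoxyphenol | Cn1c(N)ncc1Cc1cc(OC)c(O)c(OC)c1
F3 | step 4 | (±)-4-({2-amino-4-[hydroxy(4-methoxyphenyl)methyl]-1-methyl-1H-imidazol-5-yl}methyl)-2,6-dimethoxyphenol | COc1ccc(C(O)c2nc(N)n(C)c2Cc2cc(OC)c(O)c(OC)c2)cc1
F4 | step 3 | 2-acetamido-5-(4-acetoxy-3,5-dimethoxybenzyl)-1-methyl-1H-imidazol-4-yl trifluoromethanesulfonate | CC(=O)Nc1nc(OS(=O)(=O)C(F)(F)F)c(Cc2cc(OC)c(OC(C)=O)c(OC)c2)n1C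
F5 | step 1 | (E)-2-amino-5-(4-hydroxy-3,5-dimethoxybenzylidene)-1-methyl-1,5-dihydro-4H-imidazol-4-one | CN1C(N)=NC(=O)/C1=C\c1cc(OC)c(O)c(OC)c1
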